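Start at late times, where the earlier runs have stopped moving: a flat stretch can be frozen and reckoned with.

| flask | starting material | protic impurity | free catalyst | remark | time |
|---|---|---|---|---|---|
| north-east | 0.050 M | 0.0067 M | 5 mol% | run made earlier |  |
| north | 0.050 M | 0.015 M | 5 mol% | run made earlier |  |
| teal | 0.050 M | 0.0100 M | 5 mol% |  | 30 min |
| red | 0.050 M | 0.0100 M | 5 mol% |  | 40 min |

| run | time / min | product / % | catalyst intermediate B / % | catalyst intermediate A / % | starting material / % |
|---|---|---|---|---|---|
| north-east | 2.00 | 49.1 | 1.4 | 3.3 | 35.2 |
| north-east | 6.00 | 86.0 | 0.3 | 0.4 | 0.9 |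
| north-east | 10.0 | 87.7 | 0 | 0 | 0 |
| north-east | 15.0 | 87.0 | 0.3 | 0.5 | 0 |
| north-east | 20.0 | 85.7 | 0 | 1.6 | 0 |
| north-east | 30.0 | 87.6 | 0.7 | 0 | 1.0 |
| north-east | 40.0 | 85.2 | 1.1 | 0 | 0 |
| north | 2.00 | 44.3 | 1.7 | 1.7 | 20.6 |
| north | 6.00 | 70.1 | 0 | 1.9 | 1.0 |
| north | 10.0 | 69.9 | 0 | 1.0 | 0 |
| north | 15.0 | 68.8 | 0 | 0.3 | 0 |
| north | 20.0 | 70.9 | 0 | 0 | 1.3 |
| north | 30.0 | 69.1 | 0 | 0.5 | 0 |
| north | 40.0 | 70.1 | 0 | 1.5 | 1.4 |

(each reading ± 1 percentage point)

- which of these there is most of at the end, counted by the starting material in it, teal (catalyst intermediate B / product / starting material / catalyst intermediate A)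
- which of these there is most of at the end, counted by the starting material in it, red (catalyst intermediate B / product / starting material / catalyst intermediate A)
- final amount of the leader among these, as a percentage of the starting material charged, in teal
- final amount of the leader among these, as a percentage of the starting material charged, in red

- the numbers in the tables scatter by 1 percentage point (one standard deviation)

From 10.0 min to 40.0 min product lies flat in both earlier runs, and starting material reads no higher than 1.4%. Average product over those readings:

north-east plateau = 86.6%
north plateau = 69.8%

The rest of the charge went elsewhere, and the north run, with twice the impurity, lost more than the north-east run. So divide the loss by the impurity charged, both counted per starting material. Call the result the loss per impurity, the starting material lost for each impurity consumed, with both runs pooled and the charged impurity taken as consumed, since impurity is not among the readings: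

loss per impurity = total lost / total impurity equivalents = 1.00

Taken singly, the runs read 0.997 and 1.01, so freeze it. Now reckon teal and red, which differ in time and whose 30 min and 40 min lie inside the flat stretch of the earlier runs, again with the charged impurity taken as consumed:

product = 1 − loss per impurity × impurity equivalents = 79.9%

The forecast calls the loss one-to-one, “each impurity molecule consumes one starting-material equivalent”, and names product in teal and product in red, at 80% and 80%.

The flask gives product at 79.5% in teal and product at 79.5% in red.

    starting material + free catalyst → catalyst intermediate A (k = 14.8 M⁻¹ s⁻¹)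
    catalyst intermediate A ⇌ catalyst intermediate B (K = 2.40, k = 0.287 s⁻¹)
    catalyst intermediate B ⇌ free catalyst + product (K = 0.460 M, k = 0.234 s⁻¹)
    starting material + protic impurity → quenched substrate (k = 1.60 M⁻¹ s⁻¹)

In teal the slowest mode at 30.0 min has a half-life of 0.350 min, far shorter than the 30 min allowed, and a tenfold time changes nothing. Teal's impurity ends at 0.14% of its charge, with quenched substrate at 20.0% of the starting material.

Take the neighbour flask, teal with 0.013 M starting material. Its 0.769 equivalents, taken as consumed, reckon to 22.7% product. The neighbour flask gives 40.7%: starting material, the limiting reagent there, falls to 0% with 23% of the impurity left, and counting the impurity consumed, the loss per impurity reckons to 40.5%.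

The numbers in the tables are simulated for an exercise; scatter was added.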